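**Retrosynthetic overview**

1. Feature: ring A (C1' isobutyryl, C2' O, C3' CH2 bridge, C4' O, C5' Me, C6' O) is a hexasubstituted benzene in which C6'–C5'–C4'–C3' is a 1,3-dioxygenated four-carbon unit and C1'–C2' is an acyl-bearing two-carbon unit with oxygen on C2'.
2. Last ring: C3'–C2' and C6'–C1' by [4+2] benzannulation of a 1-methoxy-1,3-bis(silyloxy)diene that already carries rings B and C with 1-ethoxy-4-methylpent-1-yn-3-one; one global ether cleavage follows.
3. The diene comes from a β-keto ester, made by Lewis-acid γ-benzylation of the bis(silyl) dienolate of methyl 2-methyl-3-oxobutanoate with an 8-(bromomethyl)chromanone.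
4. Ring C (O1–C2–C3–C4) from 3,5-dimethoxy-4-methylphenol and 3-methylbut-2-enoic acid. It is closed first, on a phenol whose only free hydroxyl is the one para to the methyl group, because a free methylphloroglucinol ring could close the pyranone on either flanking hydroxyl.
5. Order of rings: B (from 2,6-dimethoxytoluene) → C (step 2) → A (step 10).

Key step: step 10

Remarks on the chemistry:
- Chromanone numbering (O1, C2, C3, C4, C4a, C5–C8, C8a) is used for rings B and C, primed numbers for ring A.
- The chromanone ketone is enolisable. The side chain is therefore attached under Lewis-acid conditions, and the ketone passes through the key step as its trimethylsilyl enol ether, formed together with the diene and lost in the acidic work-up.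
- Assumption: 12 (one stereocentre) is racemic and 18 is a transient diastereomer mixture; this has no consequence because the target has no stereocentre.
- LDA and n-BuLi are taken as commercial solutions.

**Route**

Step 1
Reactants: 1 dimethoxytoluene (1,3-dimethoxy-2-methylbenzene)
Product: 3 phenol (3,5-dimethoxy-4-methylphenol), via aryl pinacol boronate 2 (not isolated)
Conditions: B2pin2, [Ir(OMe)(cod)]2 (1 mol %), dtbpy (2 mol %), THF, 80 °C; then 30% H2O2, aq NaOH, 0 °C → rt
Reagents that add atoms: hydrogen peroxide, OO (the phenol oxygen); bis(pinacolato)diboron, CC1(C)OB(OC1(C)C)B1OC(C)(C)C(C)(C)O1 (boron of 2 only, not retained in 3)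
Why: Iridium-catalysed C–H borylation is sterically controlled and the hydrogen para to the methyl group is the only one without an ortho substituent, so 2 should form there and its oxidation gives the phenol (one-pot C–H borylation/oxidation).

Step 2
Reactants: 3 phenol (3,5-dimethoxy-4-methylphenol); 4 3-methylbut-2-enoic acid
Product: 6 dimethoxychromanone (5,7-dimethoxy-2,2,6-trimethylchroman-4-one), via aryl enone 5 (not isolated)
Conditions: P2O5/MsOH (Eaton's reagent), 70 °C
Reagents that add atoms: none
Why: Friedel–Crafts acylation by the activated acid occurs ortho to the hydroxyl (the two such positions are equivalent) and the enone 5 closes by oxa-Michael addition of the only free hydroxyl, the oxygen para to the methyl group, so the 6-methyl chromanone is the only possible ring C isomer (acid-mediated chromanone annulation).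

Step 3
Reactants: 6 dimethoxychromanone (5,7-dimethoxy-2,2,6-trimethylchroman-4-one)
Product: 7 benzylic bromide (8-(bromomethyl)-5,7-dimethoxy-2,2,6-trimethylchroman-4-one)
Conditions: (CH2O)n, 33% HBr in AcOH, rt
Reagents that add atoms: formaldehyde (as paraformaldehyde), C=O; hydrogen bromide, Br
Why: Blanc-type bromomethylation (electrophilic substitution by protonated formaldehyde, then OH to Br exchange) can only take place at C8, the single unsubstituted ring carbon, which is activated by O1, 7-OMe and 5-OMe.

Step 4
Reactants: 8 methyl 2-methyl-3-oxobutanoate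
Product: 9 silyl enol ether (methyl 2-methyl-3-(trimethylsilyloxy)but-2-enoate)
Conditions: TMSCl, Et3N, hexane, rt
Reagents that add atoms: chlorotrimethylsilane, C[Si](C)(C)Cl
Why: O-silylation of the enol form of a β-keto ester with TMSCl/Et3N is standard silyl enol ether formation and gives the conjugated 3-silyloxy enoate.

Step 5
Reactants: 9 silyl enol ether (methyl 2-methyl-3-(trimethylsilyloxy)but-2-enoate)
Product: 10 simple diene (1-methoxy-2-methyl-1,3-bis(trimethylsilyloxy)buta-1,3-diene)
Conditions: LDA, THF, −78 °C; then TMSCl, −78 °C → rt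
Reagents that add atoms: chlorotrimethylsilane, C[Si](C)(C)Cl
Why: LDA removes a proton from the γ-methyl group of the silyloxy enoate (a vinylogous ester) and the dienolate is trapped on oxygen, the standard two-stage preparation of Chan-type 1,3-bis(silyloxy)dienes.

Step 6
Reactants: 7 benzylic bromide (8-(bromomethyl)-5,7-dimethoxy-2,2,6-trimethylchroman-4-one); 10 simple diene (1-methoxy-2-methyl-1,3-bis(trimethylsilyloxy)buta-1,3-diene)
Product: 12 keto ester (methyl 5-(5,7-dimethoxy-2,2,6-trimethyl-4-oxochroman-8-yl)-2-methyl-3-oxopentanoate), via silyl enol ether 11 (not isolated)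
Conditions: ZnBr2 (20 mol %), CH2Cl2, −40 → 0 °C; then 1 M HCl, THF, rt
Reagents that add atoms: none
Why: ZnBr2 ionises the bromide to a benzylic cation stabilised by O1, 7-OMe and 5-OMe, which is captured at the unsubstituted terminal carbon C4 of the bis(silyl) dienolate 10 (Lewis-acid γ-alkylation of a silyl dienol ether with an SN1-active halide, Mukaiyama–Reetz type), conditions under which the enolisable chromanone ketone is inert, unlike under dianion alkylation; acid work-up hydrolyses 11 so that 12 can be chromatographed.

Step 7
Reactants: 12 keto ester (methyl 5-(5,7-dimethoxy-2,2,6-trimethyl-4-oxochroman-8-yl)-2-methyl-3-oxopentanoate)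
Product: 11 silyl enol ether (methyl 5-(5,7-dimethoxy-2,2,6-trimethyl-4-oxochroman-8-yl)-2-methyl-3-(trimethylsilyloxy)pent-2-enoate)
Conditions: TMSCl, Et3N, hexane/CH2Cl2, rt
Reagents that add atoms: chlorotrimethylsilane, C[Si](C)(C)Cl
Why: Enol silylation as in step 4, selective because only the β-keto ester is acidic enough for TMSCl/Et3N while the chromanone ketone is untouched; 11 is regenerated here from purified 12.

Step 8
Reactants: 11 silyl enol ether (methyl 5-(5,7-dimethoxy-2,2,6-trimethyl-4-oxochroman-8-yl)-2-methyl-3-(trimethylsilyloxy)pent-2-enoate)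
Product: 13 tris-silyl diene ((3Z)-5-[5,7-dimethoxy-2,2,6-trimethyl-4-(trimethylsilyloxy)-2H-chromen-8-yl]-1-methoxy-2-methyl-1,3-bis(trimethylsilyloxy)penta-1,3-diene)
Conditions: LDA (2.3 equiv), THF, −78 °C; then TMSCl (2.6 equiv), −78 → 0 °C
Reagents that add atoms: chlorotrimethylsilane, C[Si](C)(C)Cl
Why: Two equivalents of LDA deprotonate the γ-CH2 of the silyloxy enoate and C3 of the chromanone and both enolates are trapped on oxygen (kinetic enolate silylation), the C3=C4 bond of the diene forming Z so that the benzylic substituent avoids the C2 methyl group (allylic strain).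

Step 9
Reactants: 14 ethoxyacetylene; 15 Weinreb amide (N-methoxy-N-methylisobutyramide)
Product: 17 ethoxy ynone (1-ethoxy-4-methylpent-1-yn-3-one), via lithium ethoxyacetylide 16 (not isolated)
Conditions: n-BuLi, THF, −78 °C; then 15, −78 → 0 °C; aq NH4Cl
Reagents that add atoms: none
Why: The lithium acetylide is acylated by the Weinreb amide, whose chelated tetrahedral intermediate prevents over-addition (Weinreb ketone synthesis).

Step 10
Reactants: 13 tris-silyl diene ((3Z)-5-[5,7-dimethoxy-2,2,6-trimethyl-4-(trimethylsilyloxy)-2H-chromen-8-yl]-1-methoxy-2-methyl-1,3-bis(trimethylsilyloxy)penta-1,3-diene); 17 ethoxy ynone (1-ethoxy-4-methylpent-1-yn-3-one)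
Product: 20 ring A ethyl ether (1-[3-[(5,7-dimethoxy-2,2,6-trimethyl-4-oxochroman-8-yl)methyl]-2-ethoxy-4,6-dihydroxy-5-methylphenyl]-2-methylpropan-1-one), via cyclohexadiene cycloadduct 18 (not isolated), via silylated arene 19 (not isolated)
Conditions: 17 (1.5 equiv), PhMe, 70 °C (sealed); then 1 M HCl, THF, rt
Reagents that add atoms: none
Why: Proposed new method: the electron-rich diene 13 and the push-pull alkyne 17 should combine in a polarised, asynchronous Diels–Alder reaction in which diene C4 (future C3', carrying the ring B benzyl group) bonds to the ethoxy-bearing β-carbon of the ynone (future C2') and the ketene acetal carbon (future C6') bonds to the α-carbon (future C1'); in the stepwise limit this is a Mukaiyama–Michael addition followed by 6-exo-trig Claisen-type closure, with the same connectivity. The cycloadduct 18 should expel MeOSiMe3 from its mixed silyl methyl ketal carbon and the resulting cyclohexadienone enolise through H-3' to the arene 19, whose remaining silyl groups (ring A silyl ether and chromene enol ether) are cleaved by the acidic work-up. The closest known reaction is the benzannulation of 1-alkoxy-1,3-bis(silyloxy)dienes with alkynyl ketones and alkynoates to resorcinols; new here is a dienophile with an alkoxy group on the β-carbon, which supplies the third oxygen of the phloroglucinol but lowers the electrophilicity of the alkyne, hence the heating (kept below the temperature at which ethoxyalkynes lose ethylene) and ZnCl2 (10 mol %) as an optional catalyst. Ring A is closed by an intermolecular [4+2] process that forms two bonds, and no stereocentre remains because both sp3 carbons of 18 are flattened on aromatisation. The selectivity needed is regiochemical, diene C4 to the ynone β-carbon, and it is secured by matched polarisation: the largest HOMO coefficient of the diene is at C4 and the β-carbon of the ynone is its oxocarbenium-like vinylogous acyl position, so the isobutyryl group ends up between the C2' and C6' oxygens. The chromanone silyl enol ether is a far weaker nucleophile than the bis(silyloxy)diene and should remain a spectator.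

Step 11
Reactants: 20 ring A ethyl ether (1-[3-[(5,7-dimethoxy-2,2,6-trimethyl-4-oxochroman-8-yl)methyl]-2-ethoxy-4,6-dihydroxy-5-methylphenyl]-2-methylpropan-1-one)
Product: 21 target (1-[3-[(5,7-dihydroxy-2,2,6-trimethyl-4-oxochroman-8-yl)methyl]-2,4,6-trihydroxy-5-methylphenyl]-2-methylpropan-1-one)
Conditions: BBr3 (8 equiv), CH2Cl2, −78 → 0 °C; then MeOH, H2O
Reagents that add atoms: none
Why: BBr3 cleaves aryl alkyl ethers by Lewis-acid complexation and bromide attack on the alkyl group; the 2'-ethyl and 5-methyl ethers are activated by chelation to their ortho carbonyl groups and the hindered 7-methyl ether is twisted out of conjugation and therefore basic, so all three should be cleaved at or below 0 °C, where the chromanone and the methylene bridge should survive.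

**Compound list**

1 | 2,6-dimethoxytoluene (1,3-dimethoxy-2-methylbenzene) | COc1cccc(OC)c1C | starting material
2 | 2-(3,5-dimethoxy-4-methylphenyl)-4,4,5,5-tetramethyl-1,3,2-dioxaborolane | COc1cc(cc(OC)c1C)B1OC(C)(C)C(C)(C)O1 | intermediate
3 | 3,5-dimethoxy-4-methylphenol | COc1cc(O)cc(OC)c1C | intermediate
4 | 3-methylbut-2-enoic acid | CC(C)=CC(O)=O | starting material
5 | 1-(6-hydroxy-2,4-dimethoxy-3-methylphenyl)-3-methylbut-2-en-1-one | CC(C)=CC(=O)c1c(O)cc(OC)c(C)c1OC | intermediate
6 | 5,7-dimethoxy-2,2,6-trimethylchroman-4-one | COc1cc2OC(C)(C)CC(=O)c2c(OC)c1C | intermediate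
7 | 8-(bromomethyl)-5,7-dimethoxy-2,2,6-trimethylchroman-4-one | COc1c(CBr)c2OC(C)(C)CC(=O)c2c(OC)c1C | intermediate
8 | methyl 2-methyl-3-oxobutanoate | COC(=O)C(C)C(C)=O | starting material
9 | methyl 2-methyl-3-(trimethylsilyloxy)but-2-enoate | COC(=O)C(C)=C(C)O[Si](C)(C)C | intermediate
10 | 1-methoxy-2-methyl-1,3-bis(trimethylsilyloxy)buta-1,3-diene | COC(O[Si](C)(C)C)=C(C)C(=C)O[Si](C)(C)C | intermediate
11 | methyl 5-(5,7-dimethoxy-2,2,6-trimethyl-4-oxochroman-8-yl)-2-methyl-3-(trimethylsilyloxy)pent-2-enoate (enol ether geometry not defined) | COC(=O)C(C)=C(CCc1c(OC)c(C)c(OC)c2C(=O)CC(C)(C)Oc12)O[Si](C)(C)C | intermediate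
12 | methyl 5-(5,7-dimethoxy-2,2,6-trimethyl-4-oxochroman-8-yl)-2-methyl-3-oxopentanoate (racemic) | COC(=O)C(C)C(=O)CCc1c(OC)c(C)c(OC)c2C(=O)CC(C)(C)Oc12 | intermediate
13 | (3Z)-5-[5,7-dimethoxy-2,2,6-trimethyl-4-(trimethylsilyloxy)-2H-chromen-8-yl]-1-methoxy-2-methyl-1,3-bis(trimethylsilyloxy)penta-1,3-diene (C1=C2 geometry not defined) | COC(O[Si](C)(C)C)=C(C)/C(O[Si](C)(C)C)=C/Cc1c(OC)c(C)c(OC)c2C(O[Si](C)(C)C)=CC(C)(C)Oc12 | intermediate
14 | ethoxyacetylene | CCOC#C | starting material
15 | N-methoxy-N-methylisobutyramide | CC(C)C(=O)N(C)OC | starting material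
16 | lithium ethoxyacetylide | CCOC#C[Li] | intermediate
17 | 1-ethoxy-4-methylpent-1-yn-3-one | CCOC#CC(=O)C(C)C | intermediate
18 | 1-[3-[[5,7-dimethoxy-2,2,6-trimethyl-4-(trimethylsilyloxy)-2H-chromen-8-yl]methyl]-2-ethoxy-6-methoxy-5-methyl-4,6-bis(trimethylsilyloxy)cyclohexa-1,4-dien-1-yl]-2-methylpropan-1-one (diastereomer mixture) | COC1(O[Si](C)(C)C)C(C)=C(O[Si](C)(C)C)C(Cc2c(OC)c(C)c(OC)c3C(O[Si](C)(C)C)=CC(C)(C)Oc23)C(OCC)=C1C(=O)C(C)C | intermediate
19 | 1-[3-[[5,7-dimethoxy-2,2,6-trimethyl-4-(trimethylsilyloxy)-2H-chromen-8-yl]methyl]-2-ethoxy-6-hydroxy-5-methyl-4-(trimethylsilyloxy)phenyl]-2-methylpropan-1-one | CCOc1c(Cc2c(OC)c(C)c(OC)c3C(O[Si](C)(C)C)=CC(C)(C)Oc23)c(O[Si](C)(C)C)c(C)c(O)c1C(=O)C(C)C | intermediate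
20 | 1-[3-[(5,7-dimethoxy-2,2,6-trimethyl-4-oxochroman-8-yl)methyl]-2-ethoxy-4,6-dihydroxy-5-methylphenyl]-2-methylpropan-1-one | CCOc1c(Cc2c(OC)c(C)c(OC)c3C(=O)CC(C)(C)Oc23)c(O)c(C)c(O)c1C(=O)C(C)C | intermediate
21 | 1-[3-[(5,7-dihydroxy-2,2,6-trimethyl-4-oxochroman-8-yl)methyl]-2,4,6-trihydroxy-5-methylphenyl]-2-methylpropan-1-one (CNP0186856.0) | Cc1c(O)c(Cc2c(O)c(C)c(O)c3c2OC(C)(C)CC3=O)c(O)c(C(=O)C(C)C)c1O | target

**Step count and risks**

Total steps: 11. Longest linear sequence: 8 steps (1, 2, 3, 6, 7, 8, 10, 11); side branches are steps 4–5 (diene 10) and step 9 (ynone 17).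

Steps most likely to fail:

Step 10 (Proposed new method). The push-pull alkyne may be too weak an electrophile. Cycloaddition could then be outrun by protodesilylation of the diene or by thermal loss of ethylene from the ynol ether, and under Lewis acid the diene could add to the ynone carbonyl instead. The fallback uses known chemistry and brings ring A in preformed; it sets out from bromide 7. 2-Methylphloroglucinol is C-acylated with isobutyryl chloride (AlCl3, Friedel–Crafts acylation) to 1-(2,4,6-trihydroxy-3-methylphenyl)-2-methylpropan-1-one F1. The single free ring carbon of F1 is benzylated by 7 (ZnBr2 cat., CH2Cl2/dioxane, Friedel–Crafts alkylation) to the bridged diarylmethane F2, the 2'-hydroxy analogue of 20. Ether cleavage under the conditions of step 11 then gives 21, where the fallback rejoins the route.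

Step 11. While the unchelated 7-methyl ether is being cleaved, the electron-rich diarylmethane bridge may undergo acid-promoted fission or scrambling, or the chromanone may open and reclose onto the 5-oxygen. The fallback removes all ether cleavage from the bridged stage; it sets out from 10, 17 and 6 and returns at 21. The benzannulation of step 10, run on the simple diene 10 with 17, gives 1-(2-ethoxy-4,6-dihydroxy-5-methylphenyl)-2-methylpropan-1-one F3, whose chelated ethyl ether is cleaved by BCl3 (CH2Cl2, −78 → 0 °C) to give F1. Separately, 6 is demethylated with BBr3 to 5,7-dihydroxy-2,2,6-trimethylchroman-4-one F4, which undergoes Mannich aminomethylation at C8, its only free ring carbon (CH2O, Me2NH, EtOH), to the Mannich base F5. Heating F5 with F1 (dioxane, 100 °C) generates the ortho-quinone methide of ring B, which alkylates the free carbon of F1 and gives 21 directly.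

Step 3. Over-alkylation may occur, with the benzylic bromide or its cation attacking unreacted 6 to give a diarylmethane, and acid-catalysed hydroxymethylation may occur at C3 of the ketone. The fallback sets out from 6 and introduces the carbon at the aldehyde level. Vilsmeier–Haack formylation (POCl3, DMF, 70 °C) gives 5,7-dimethoxy-2,2,6-trimethyl-4-oxochroman-8-carbaldehyde F6. Chemoselective NaBH4 reduction of the aldehyde (MeOH, −20 °C) gives the benzylic alcohol F7, and PBr3 (CH2Cl2, 0 °C) converts it to 7, where the route is rejoined.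

**Further compounds**

F1 | step 10 | 1-(2,4,6-trihydroxy-3-methylphenyl)-2-methylpropan-1-one | CC(C)C(=O)c1c(O)cc(O)c(C)c1O
F2 | step 10 | 1-[3-[(5,7-dimethoxy-2,2,6-trimethyl-4-oxochroman-8-yl)methyl]-2,4,6-trihydroxy-5-methylphenyl]-2-methylpropan-1-one | CC(C)C(=O)c1c(O)c(C)c(O)c(Cc2c(OC)c(C)c(OC)c3C(=O)CC(C)(C)Oc23)c1O
F3 | step 11 | 1-(2-ethoxy-4,6-dihydroxy-5-methylphenyl)-2-methylpropan-1-one | CCOc1cc(O)c(C)c(O)c1C(=O)C(C)C
F4 | step 11 | 5,7-dihydroxy-2,2,6-trimethylchroman-4-one | Cc1c(O)cc2OC(C)(C)CC(=O)c2c1O
F5 | step 11 | 8-[(dimethylamino)methyl]-5,7-dihydroxy-2,2,6-trimethylchroman-4-one | CN(C)Cc1c(O)c(C)c(O)c2C(=O)CC(C)(C)Oc12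
F6 | step 3 | 5,7-dimethoxy-2,2,6-trimethyl-4-oxochroman-8-carbaldehyde | COc1c(C=O)c2OC(C)(C)CC(=O)c2c(OC)c1C
F7 | step 3 | 8-(hydroxymethyl)-5,7-dimethoxy-2,2,6-trimethylchroman-4-one | COc1c(CO)c2OC(C)(C)CC(=O)c2c(OC)c1C
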